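I will spend nothing on the ash flask at 15 h unless more than 2 percentage points of G can still come, so I turn the question round and ask what that would take.

the same everywhere: Z 0.50 M; L 0.50 M; D 1 mol%

| run | X | remark | time |
|---|---|---|---|
| ash | 1.1 equiv | the very flask that is asked about, followed so far |  |
| elm | 2.2 equiv | run made earlier |  |
| flask | 1.10 equiv |  | 15 h |

- ash (time / min: G / %, Z / %): 90.0: 44.9, 5.7; 180: 47.2, 2.4; 300: 48.8, 1.3; 360: 48.8, 1.4; 480: 49.4, 0.6; 600: 49.6, 1.1; 720: 49.9, 0.2
- elm (time / min: G / %, Z / %): 5.00: 37.1, 13.0; 10.0: 43.1, 6.9; 15.0: 45.8, 4.0; 20.0: 47.2, 2.6; 25.0: 47.7, 1.6; 30.0: 48.4, 0.9; 40.0: 49.3, 0.5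

(scatter of a reading: 0.3 percentage points)

- autumn: at 15 h add X, 100% of the amount charged, then wait 8.0 h
- spring: at 15 h add D, 100% of the amount charged, then wait 8.0 h
- midnight: at 15 h take out 90% of the G then present, then wait 8.0 h
- noon: change nothing and wait 8.0 h more

- D is single-handed; Z and L are mirror images of each other, charged as a racemate, each of them at the stated concentration
- G that was removed still counts
- the earlier runs were read with a standard deviation of 0.3 percentage points
- additions bring no volume worth counting

- G, in percent of the Z and L together first charged, at 15 h
- the option that brings most further G ("none" if no option brings more than 2 percentage points) (autumn / spring / midnight / noon / none)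
- G present, with what was taken out counted in, in percent of the Z and L together first charged, after autumn
- G present, with what was taken out counted in, in percent of the Z and L together first charged, after noon

G plus Z reads 50.1% at 720 min in ash and 49.8% at 40.0 min in elm, so I read G as drawn from Z, and I take one X to each G. My reach is 50.0%: the G the charges can pay for, set by the smaller of charged [X] and [Z], in percent of the Z and L together charged. By charge the ash flask holds less Z than X, so on the charges Z sets the reach.

The opposite outcome needs G below 48.0% at 15 h. Yet ash already read 48.8% at 300 min, above that, which left a room under the reach of 1.2 points. At 720 min the room reads 0.1 points, with a scatter of 0.3 points. The other way out is L feeding G, which would carry G past the reach, and the last ash reading stands level with it. My own call is therefore that no option pays.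

The forecast gives 49.9% at 15 h, 50% after autumn, 50% after noon and none as best: "Adding X, adding D, removing G or simply waiting therefore cannot gain 2 points."

The flask gives 49.6%, 50.0% after autumn, 49.7% after noon and none as best.

    X + D + Z → D + G (k = 96.0 /M²/min)
    X + D + L → D + J (k = 1.90 /M²/min)
    2 D ⇌ Q (K = 1100 /M, k = 25.0 /M/min)

The room at 15 h is 0.40 points, and autumn, the largest gain, brings 0.42 points. A neighbour flask charged with 0.280 equiv of X has a reach of 14.0%; it gives 13.7%, with X at 0%. The ash flask is close to rest at 15 h but not there, with a slowest half-life of 19.5 h. Between 900 min and 9000 min, X goes from 1.65% of its charge to 0%, J from 4.51% to 5.20%, and Z from 0.420% to 0.196%.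

The readings were generated by integration from invented constants; the scatter is artificial.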